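The question for the red flask is what stands in it at the asked time, and which option adds most E.

| flask | L | temperature | remark | time |
|---|---|---|---|---|
| red | 0.20 M | 80 °C | the very flask that is asked about, followed so far |  |
| blue | 0.20 M | 86 °C | run made earlier |  |
| flask | 0.20 M | 80 °C |  | 80 min |

| red: time / min | red: E / % | blue: time / min | blue: E / % |
|---|---|---|---|
| 4.00 | 23.8 | 4.00 | 34.5 |
| 12.0 | 23.9 | 12.0 | 34.7 |
| 25.0 | 24.4 | 25.0 | 33.5 |
| 40.0 | 23.8 | 40.0 | 34.1 |
| 50.0 | 24.5 | 50.0 | 34.1 |
| 60.0 | 24.9 | 60.0 | 34.6 |

(readings scatter by 0.5 percentage points)

- Saturday's: change nothing and wait 25 min more
- Friday's: at 80 min raise the temperature by 15 K, then wait 25 min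
- Thursday's: at 80 min take out 90% of the E then present, then wait 25 min
- Wednesday's: at 80 min add L, 50.0% of the amount charged, then wait 25 min

- E that was removed still counts
- additions bring no volume worth counting

1. E, in percent of the L first charged, at 80 min
2. which option adds most E ("none" when 2 percentage points or less is all one gets) (Saturday's / Friday's / Thursday's / Wednesday's / none)
3. E present, with what was taken out counted in, in percent of the L first charged, after Saturday's
4. E present, with what was taken out counted in, in percent of the L first charged, after Thursday's

The red readings lie flat from 4.00 min on, with a mean of 24.2%; this is the plateau share, the fraction of the charge standing as E once the fast step has come to rest. The blue plateau reads 34.2%. My own reckoning therefore puts the red flask at the plateau share, at the asked time and after Saturday's wait alike.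

Because the plateau stood by 4.00 min, earlier than the end of the 25 min wait, Thursday's flask can be reckoned as rebalanced. Call the pool the fraction of the charge that passes between E and its partner. E then keeps its share of the pool, and the total is what was taken plus that share of the pool that remains. If nothing returned, the total would stay at 24.2%, the crude floor. A pool as large as the charge gives the ceiling, 40.7%. If the material standing as E in blue is available in red too, the pool is at least 34.2%, which lifts the floor to 30.6%.

Thursday's then gains at most 17 percentage points, and Wednesday's about 12 points if the added L follows the plateau share. A straight line through the two plateaus gives Friday's about 25 points, more than either, so my choice is Friday's.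

The forecast puts E at 24.2% at the asked time and 24.2% after Saturday's, chooses Friday's, and gives 40.7% after Thursday's, on the ground that “The plateau is reached quickly and shifts with temperature”. Its Thursday value stands at the top of the bracket.

The flask gives 24.3% E at the asked time, and 24.3% after Saturday's. Friday's adds most, 21 points, and Thursday's reaches 38.6%, inside the bracket .

    L → E (k = 0.272 s⁻¹, Ea = 81.0 kJ mol⁻¹)
    2 L → Q (k = 0.642 L mol⁻¹ s⁻¹, Ea = 45.0 kJ mol⁻¹)
    E ⇌ Z (K = 1.90, k = 0.0142 s⁻¹, Ea = 100 kJ mol⁻¹, ΔH = −90.0 kJ mol⁻¹)
    (constants at 80 °C)

At 80.0 min the flask holds 29.6% of the charge as Q, each Q counting as two L, while E and Z together hold 70.4%, which is the pool. The plateau share as read, taken over this pool, gives E a share of 34.4%, and Thursday's comes out at 38.5%. The neighbour flask, at the same 80 °C but with 0.080 M of L, has a pool of 84.8%, so the same share gives 29.2%, and that flask stands at 29.3% E.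

The earlier runs and the new flask come from a simulation with constants of no real substance; the scatter is artificial.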